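The runs were generated by integration for an exercise, and the scatter is random.

Which recipe leaves the most target at the end, and should the first nucleophile be fed in or charged at once?

| flask | substrate | first nucleophile | second nucleophile | temperature | remark | time |
|---|---|---|---|---|---|---|
| beta | 0.050 M | 0.060 M | 0.075 M | 85 °C | run made earlier |  |
| alpha | 0.025 M | 0.060 M | 0.075 M | 96 °C | run made earlier |  |
| epsilon | 0.038 M | 0.060 M | 0.075 M | 85 °C | run made earlier |  |
| south | 0.050 M | 0.0600 M (fed, over 40 h) | 0.0750 M | 90 °C | all else is in the flask from the start; the feed brings no volume worth counting | 3.0 d |
| north-west | 0.050 M | 0.0600 M (fed, over 10 h) | 0.0750 M | 90 °C | all else is in the flask from the start; the feed brings no volume worth counting | 3.0 d |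
| north | 0.050 M (fed, over 40 h) | 0.0600 M | 0.0750 M | 90 °C | all else is in the flask from the start; the feed brings no volume worth counting | 3.0 d |
| south-east | 0.050 M | 0.0600 M | 0.0750 M | 90 °C | everything together at the start | 3.0 d |
| south-west | 0.050 M (fed, over 40 h) | 0.0600 M | 0.0750 M |  | the addition at 50 °C, then warmed to 90 °C; the feed brings no volume worth counting | 3.0 d |

beta run (percent of the substrate charged)

| time / h | target / % |
|---|---|
| 2.50 | 0 |
| 6.00 | 5 |
| 12.0 | 9 |
| 20.0 | 13 |
| 25.0 | 17 |
| 30.0 | 18 |
| 40.0 | 18 |

alpha run (percent of the substrate charged)

| time / d | target / % |
|---|---|
| 0.250 | 12 |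
| 0.333 | 17 |
| 0.500 | 22 |
| 0.833 | 20 |
| 1.25 | 14 |
| 2.08 | 7 |
| 3.00 | 4 |

epsilon run (percent of the substrate charged)

| time / d | target / % |
|---|---|
| 0.417 | 9 |
| 0.833 | 17 |
| 1.25 | 20 |
| 1.67 | 20 |
| 2.00 | 19 |
| 2.50 | 20 |
| 3.00 | 20 |

(standard deviation of a reading: 1.5 percentage points)



1. the flask that comes out highest in amount of target, in percent of the substrate charged, or "all alike" when all lie within 1.5 percentage points (south / north-west / north / south-east / south-west / all alike)
2. target at the end, in percent of the substrate charged, south
3. target at the end, in percent of the substrate charged, north-west
4. target at the end, in percent of the substrate charged, north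
5. target at the end, in percent of the substrate charged, south-east
6. target at the end, in percent of the substrate charged, south-west

The beta run showed 0% target at 2.50 h before it climbed, and I read that lag as an intermediate which both nucleophiles can catch. For a zero on the scale I took the case where neither is preferred, a selectivity factor of one, so that each catches in proportion to its concentration. That gives the even-odds share, c(first nucleophile) divided by the sum of c(first nucleophile) and c(second nucleophile), and as charged it is 44.4%. The best readings, 22% in the alpha run and 20% in the epsilon run, stood lower than that share, and the alpha run then fell to 4% at 3.00 d, so I did not take target as safe once made.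

My decision concerned the feed of first nucleophile. In south, with half of it in and the second nucleophile counted as charged, the share is 28.6%, less than the even-odds share as charged. So I decided to charge the first nucleophile at the start and drop that feed. With a feed of substrate both nucleophiles stand at their charge from the start, so the share starts at 44.4%.

The forecast chose south, with 32% for south, 24% for north-west, 9% for north, 19% for south-east and 19% for south-west, on the ground that “Feeding first nucleophile slowly starves over-reaction, so higher”. My reckoning pointed the other way on south.

    substrate → intermediate (k = 5.20 × 10⁻⁴ min⁻¹, Ea = 121 kJ mol⁻¹)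
    first nucleophile + intermediate → target (k = 0.250 L mol⁻¹ min⁻¹, Ea = 71.0 kJ mol⁻¹)
    second nucleophile + intermediate → other capture product (k = 0.150 L mol⁻¹ min⁻¹, Ea = 87.0 kJ mol⁻¹)
    target → over-reaction product (k = 5.40 × 10⁻⁴ min⁻¹, Ea = 112 kJ mol⁻¹)
    (constants at 90 °C)

The highest flask was south-west, at 19.9%, against 11.4% for south, 12.3% for north-west, 16.7% for north and 12.4% for south-east. South-west still held 36.7% of its substrate at 3.00 d. The scheme sends target on to over-reaction product, so I counted the two together per substrate consumed: south gave 39.2% and south-east 54.5%, with the even-odds share 44.4% between them.

For a neighbour flask, which is south with 0.019 M of second nucleophile, the even-odds share as charged rises to 75.9%, more than 44.4%. The computed flask gave 71.2% on the same count, with 19.0% target at 3.00 d.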